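The pyranone bond C3–C4 is a Claisen bond: C3 lies between the lactone carbonyl C2 and the side-chain ketone, and C4 sits at the carboxyl oxidation level of a 3-hydroxybutanoate that already carries C6. The key step therefore lets a pent-4-ynoylketene, released from an acyl Meldrum's acid, acylate methyl (R)-3-hydroxybutanoate at O1, and then closes the ring of the resulting open-chain β-keto ester in the same flask by Lacey–Dieckmann condensation of C3 onto the ester carbon C4. A ruthenium-catalysed Alder-ene coupling of the alkyne with an allyl-bearing anti-aldol fragment (Noyori hydrogenation, Fráter–Seebach allylation) then builds the skipped diene.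

Key step: step 2

Remark: ring atoms are numbered O1, C2 (lactone C=O), C3, C4 (C–OH), C5, C6 (CH–CH3), and the tricarbonyl unit is drawn throughout as its 4-hydroxy enol tautomer.

Step 1
Reactants: 1 pent-4-ynoic acid; 2 Meldrum's acid (2,2-dimethyl-1,3-dioxane-4,6-dione)
Product: 3 5-(1-hydroxypent-4-yn-1-ylidene)-2,2-dimethyl-1,3-dioxane-4,6-dione (pent-4-ynoyl Meldrum's acid, enol form)
Conditions: DCC, DMAP, CH2Cl2, 0 °C → rt; dilute aq. HCl wash
Reagents that add atoms: none
Why: Carbodiimide-mediated C-acylation of the acidic methylene of Meldrum's acid should give the enolised acyl Meldrum's acid, a stable acylketene precursor, and the terminal alkyne is inert to these conditions.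

Step 2
Reactants: 3 pent-4-ynoyl Meldrum's acid; 4 methyl (3R)-3-hydroxybutanoate
Product: 7 (6R)-4-hydroxy-6-methyl-3-(pent-4-ynoyl)-5,6-dihydro-2H-pyran-2-one, via pent-4-ynoylketene 5 (not isolated), via open-chain β-keto ester 6 (not isolated)
Conditions: PhMe, 100 °C; cool, then KOt-Bu (1.5 equiv), THF, 0 °C → rt; 1 M HCl work-up
Reagents that add atoms: none
Why: Thermal retro-[4+2] fragmentation of 3 expels acetone and CO2 to give acylketene 5, which the secondary hydroxyl of 4 captures to form the O1–C2 ester bond of β-keto ester 6; KOt-Bu then deprotonates the doubly activated C3 methylene, and this enolate attacks the methyl ester carbon (future C4) in a Lacey–Dieckmann (intramolecular Claisen) condensation, losing methoxide and ending in the deprotonated tricarbonyl. The closest known reaction types are the acyl Meldrum's acid route to β-keto esters and the Lacey–Dieckmann cyclisation used for 3-acyltetramic and 3-acyltetronic acids. The pyranone ring closes in the 6-exo-trig mode at the ester carbonyl. No new stereocenter forms: C6 comes unchanged from 4, because its C–O bond is never broken and the product enolate resists retro-oxa-Michael ring opening. The selectivity needed is ring closure at carbon against E1cB loss of the β-acyloxy group to methyl crotonate; it should be secured because the alkoxide deprotonates only the β-keto ester CH2, the resulting enolate makes the acyloxy group a poor leaving group, and the stabilised tricarbonyl anion is the thermodynamic sink. The acyl group is thereby placed on C3 regiospecifically, with no separate O-to-C acyl migration.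

Step 3
Reactants: 8 (2S)-2-methylbutanoic acid; 9 tert-butyl hydrogen malonate
Product: 10 tert-butyl (4S)-4-methyl-3-oxohexanoate
Conditions: CDI, THF, rt; then 9, MgCl2, Et3N, THF/MeCN, rt → 40 °C; aq. citric acid work-up
Reagents that add atoms: none
Why: Masamune–Brooks homologation, in which the acyl imidazolide acylates the magnesium enolate of the malonate half ester and decarboxylation gives the β-keto ester; the near-neutral conditions should leave the α-stereocenter of the acid untouched.

Step 4
Reactants: 10 tert-butyl (4S)-4-methyl-3-oxohexanoate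
Product: 11 tert-butyl (3S,4S)-3-hydroxy-4-methylhexanoate
Conditions: RuCl2[(R)-BINAP] (1 mol %), H2 (10 bar), EtOH, 50 °C
Reagents that add atoms: none
Why: Noyori asymmetric hydrogenation of a β-keto ester, in which the (R)-BINAP catalyst should deliver hydrogen to the same face as in the reduction of methyl acetoacetate to the (R)-alcohol (named 3S here only because the branched C4 outranks C2); catalyst control is expected to override the weak bias of the methyl/ethyl stereocenter at C4, which is not enolised under these conditions.

Step 5
Reactants: 11 tert-butyl (3S,4S)-3-hydroxy-4-methylhexanoate; 12 allyl bromide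
Product: 13 tert-butyl (2R,3R,4S)-3-hydroxy-4-methyl-2-(prop-2-en-1-yl)hexanoate
Conditions: LiN(i-Pr)2 (2.2 equiv), THF, −78 → −20 °C; then 12, DMPU, −78 → −10 °C; aq. NH4Cl
Reagents that add atoms: none
Why: Fráter–Seebach alkylation, in which the chelated lithium alkoxide–enolate dianion is allylated on the face opposite the sec-butyl group of the six-membered chelate, which should set C2 as R, anti to the C3 hydroxyl.

Step 6
Reactants: 7 (6R)-4-hydroxy-6-methyl-3-(pent-4-ynoyl)-5,6-dihydro-2H-pyran-2-one; 13 tert-butyl (2R,3R,4S)-3-hydroxy-4-methyl-2-(prop-2-en-1-yl)hexanoate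
Product: 14 tert-butyl (2R,3R,4S)-3-hydroxy-2-[(1E)-7-[(6R)-4-hydroxy-6-methyl-2-oxo-5,6-dihydro-2H-pyran-3-yl]-4-methylidene-7-oxohept-1-en-1-yl]-4-methylhexanoate
Conditions: [CpRu(MeCN)3]PF6 (10 mol %), acetone, rt
Reagents that add atoms: none
Why: Ruthenium-catalysed Alder-ene-type alkene–alkyne coupling, in which oxidative cyclisation at cationic CpRu gives a ruthenacyclopentene with the alkene CH2 bonded to the internal alkyne carbon, and β-hydride elimination from the allylic CH2 followed by reductive elimination should give the branched 1,4-diene with the E-alkene; the unbranched propargylic position favours the branched isomer, the conditions are base-free so the enol stays protonated, and no stereocenter is touched.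

Step 7
Reactants: 14 tert-butyl ester of the target
Product: 16 (2R,3R,4S)-3-hydroxy-2-[(1E)-7-[(6R)-4-hydroxy-6-methyl-2-oxo-5,6-dihydro-2H-pyran-3-yl]-4-methylidene-7-oxohept-1-en-1-yl]-4-methylhexanoic acid (CNP0221901.1), via tris(trimethylsilyl) derivative 15 (not isolated)
Conditions: Me3SiOTf (5 equiv), 2,6-lutidine (8 equiv), CH2Cl2, 0 °C → rt; then aq. citric acid, THF, rt
Reagents that add atoms: none
Why: Silyl triflate-mediated cleavage of a tert-butyl ester, in which O-silylation of the ester carbonyl triggers loss of 2-methylpropene under lutidine buffering, so that no free strong acid is present to protonate the 1,1-disubstituted alkene or shift the β,γ-alkene; the trimethylsilyl ester, ether and enol ether of 15 should hydrolyse on the mild aqueous acid work-up without touching a stereocenter.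

Compound list
1 | pent-4-ynoic acid | C#CCCC(=O)O | starting material
2 | Meldrum's acid (2,2-dimethyl-1,3-dioxane-4,6-dione) | CC1(C)OC(=O)CC(=O)O1 | starting material
3 | 5-(1-hydroxypent-4-yn-1-ylidene)-2,2-dimethyl-1,3-dioxane-4,6-dione | C#CCCC(O)=C1C(=O)OC(C)(C)OC1=O | intermediate
4 | methyl (3R)-3-hydroxybutanoate | C[C@@H](O)CC(=O)OC | starting material
5 | pent-4-ynoylketene (hept-1-en-6-yne-1,3-dione) | C#CCCC(=O)C=C=O | intermediate
6 | methyl (3R)-3-[(3-oxohept-6-ynoyl)oxy]butanoate | C#CCCC(=O)CC(=O)O[C@H](C)CC(=O)OC | intermediate
7 | (6R)-4-hydroxy-6-methyl-3-(pent-4-ynoyl)-5,6-dihydro-2H-pyran-2-one | C#CCCC(=O)C1=C(O)C[C@@H](C)OC1=O | intermediate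
8 | (2S)-2-methylbutanoic acid | CC[C@H](C)C(=O)O | starting material
9 | tert-butyl hydrogen malonate | CC(C)(C)OC(=O)CC(=O)O | starting material
10 | tert-butyl (4S)-4-methyl-3-oxohexanoate | CC[C@H](C)C(=O)CC(=O)OC(C)(C)C | intermediate
11 | tert-butyl (3S,4S)-3-hydroxy-4-methylhexanoate | CC[C@H](C)[C@@H](O)CC(=O)OC(C)(C)C | intermediate
12 | allyl bromide (3-bromoprop-1-ene) | C=CCBr | starting material
13 | tert-butyl (2R,3R,4S)-3-hydroxy-4-methyl-2-(prop-2-en-1-yl)hexanoate | C=CC[C@@H](C(=O)OC(C)(C)C)[C@H](O)[C@@H](C)CC | intermediate
14 | tert-butyl (2R,3R,4S)-3-hydroxy-2-[(1E)-7-[(6R)-4-hydroxy-6-methyl-2-oxo-5,6-dihydro-2H-pyran-3-yl]-4-methylidene-7-oxohept-1-en-1-yl]-4-methylhexanoate | C=C(C/C=C/[C@@H](C(=O)OC(C)(C)C)[C@H](O)[C@@H](C)CC)CCC(=O)C1=C(O)C[C@@H](C)OC1=O | intermediate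
15 | trimethylsilyl ester of the target acid, carrying a trimethylsilyl ether on the side-chain hydroxyl and a trimethylsilyl enol ether on ring C4 | C=C(C/C=C/[C@@H](C(=O)O[Si](C)(C)C)[C@H](O[Si](C)(C)C)[C@@H](C)CC)CCC(=O)C1=C(O[Si](C)(C)C)C[C@@H](C)OC1=O | intermediate
16 | (2R,3R,4S)-3-hydroxy-2-[(1E)-7-[(6R)-4-hydroxy-6-methyl-2-oxo-5,6-dihydro-2H-pyran-3-yl]-4-methylidene-7-oxohept-1-en-1-yl]-4-methylhexanoic acid (CNP0221901.1) | C=C(C/C=C/[C@@H](C(=O)O)[C@H](O)[C@@H](C)CC)CCC(=O)C1=C(O)C[C@@H](C)OC1=O | target

Total step count: 7. Longest linear sequence: 5 steps (8 → 10 → 11 → 13 → 14 → 16; steps 3, 4, 5, 6, 7).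

Steps most likely to fail

Step 6. The acidic, chelating enolised tricarbonyl of 7 may bind the cationic ruthenium centre and slow turnover, and insertion with the opposite alkyne orientation would give the linear diene. The fallback sets out from 6 and 13 and comes back at 14. The thermal stage of step 2 is stopped before base is added and the neutral β-keto ester 6 is isolated. Compounds 6 and 13 are coupled with [CpRu(MeCN)3]PF6 in acetone at rt, which should give the open-chain coupled β-keto ester tert-butyl (2R,3R,4S)-3-hydroxy-2-[(1E)-9-{[(2R)-4-methoxy-4-oxobutan-2-yl]oxy}-4-methylidene-7,9-dioxonon-1-en-1-yl]-4-methylhexanoate F1. The Lacey–Dieckmann closure of the C3–C4 bond (KOt-Bu, 1.1 equiv, THF, 0 °C) is then carried out after the fragment coupling and should give 14.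

Step 2. Deprotonation next to the methyl ester could trigger E1cB expulsion of the acyloxy group, and the acylketene could self-condense, both in competition with ring closure. The fallback sets out from 4 and 1 and comes back at 7. Compound 4 is acetylated (Ac2O, pyridine, DMAP) to methyl (3R)-3-acetoxybutanoate F2. Treatment with LiN(SiMe3)2 in THF at −78 °C should bring about intramolecular Claisen condensation of the acetate enolate onto the methyl ester, again closing the ring at C3–C4, to give (6R)-4-hydroxy-6-methyl-5,6-dihydro-2H-pyran-2-one F3. DCC/DMAP coupling of F3 with 1 in CH2Cl2 should give the enol ester (6R)-6-methyl-2-oxo-5,6-dihydro-2H-pyran-4-yl pent-4-ynoate F4, which under the same DMAP conditions is expected to rearrange by Fries-type O-to-C acyl migration to 7.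

Step 7. Lewis-acid-induced migration of the 1,1-disubstituted double bond, its capture by the neighbouring enol oxygen, or incomplete ester cleavage could erode the final product. The fallback sets out from 13 and comes back at 16. The tert-butyl ester is removed before coupling (CF3CO2H, CH2Cl2, 0 °C → rt), when only a monosubstituted alkene is present, to give (2R,3R,4S)-3-hydroxy-4-methyl-2-(prop-2-en-1-yl)hexanoic acid F5. Alder-ene coupling of F5 with 7 under the conditions of step 6 should then give 16 directly, with no protecting group in the last step.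

Further compounds
F1 | step 6 | tert-butyl (2R,3R,4S)-3-hydroxy-2-[(1E)-9-{[(2R)-4-methoxy-4-oxobutan-2-yl]oxy}-4-methylidene-7,9-dioxonon-1-en-1-yl]-4-methylhexanoate | C=C(C/C=C/[C@@H](C(=O)OC(C)(C)C)[C@H](O)[C@@H](C)CC)CCC(=O)CC(=O)O[C@H](C)CC(=O)OC
F2 | step 2 | methyl (3R)-3-acetoxybutanoate | CC(=O)O[C@H](C)CC(=O)OC
F3 | step 2 | (6R)-4-hydroxy-6-methyl-5,6-dihydro-2H-pyran-2-one | C[C@@H]1CC(O)=CC(=O)O1
F4 | step 2 | (6R)-6-methyl-2-oxo-5,6-dihydro-2H-pyran-4-yl pent-4-ynoate | C#CCCC(=O)OC1=CC(=O)O[C@H](C)C1
F5 | step 7 | (2R,3R,4S)-3-hydroxy-4-methyl-2-(prop-2-en-1-yl)hexanoic acid | C=CC[C@@H](C(=O)O)[C@H](O)[C@@H](C)CC
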